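The earlier runs and the new flask were generated by integration for substances that don't exist; the scatter is artificial.

Early times interest me less for either product than for a clock that will carry this kinetic resolution from the start to the asked time.

in all of them: left-handed substrate 0.74 M; right-handed substrate 0.74 M
- epsilon: partner 0.74 M; free catalyst 130 mM; run made earlier
- gamma: partner 1.1 M; free catalyst 130 mM; run made earlier
- eta: partner 1.48 M; free catalyst 65 mM; run made earlier
- flask: partner 1.48 M; free catalyst 130 mM; time 10 h

- free catalyst is single-handed; left-handed substrate and right-handed substrate are mirror images of each other, charged as a racemate, each of them at the stated concentration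
- an excess is the difference of the two amounts in percent of their sum
- an excess is below zero if the other one leads

- excess of left-handed product over right-handed product in the product at 12 min
- excess of left-handed product over right-handed product in the product at 10 h
- part of the left-handed substrate and right-handed substrate charged together that has reacted at 10 h

eta run (percent of the left-handed substrate and right-handed substrate together charged)

| time / h | left-handed product / % | right-handed product / % | left-handed substrate / % |
|---|---|---|---|
| 1.00 | 6.4 | 3.7 | 43.4 |
| 2.00 | 10.2 | 5.6 | 38.5 |
| 3.00 | 14.9 | 8.7 | 34.2 |
| 6.00 | 22.3 | 13.1 | 25.6 |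
| 12.0 | 32.9 | 19.1 | 15.7 |

In eta the partner charge equals the two substrates together, as it does in the flask. I take one partner per substrate and a rate that goes as catalyst times substrate times partner. The conversion odds, product over what is not yet product, should then grow with catalyst charge times time, and I call their slope the turnover constant. Each reading is good to 0.5 percentage points, one standard deviation. Reading eta, the row at 6.00 h gives 1.41 L mol⁻¹ h⁻¹, the first row gives 1.73 L mol⁻¹ h⁻¹, which is higher on a small product, and the last row gives 1.39 L mol⁻¹ h⁻¹, which I carry as the turnover constant.

epsilon run (percent of the left-handed substrate and right-handed substrate together charged)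

| time / h | left-handed product / % | right-handed product / % | left-handed substrate / % |
|---|---|---|---|
| 2.50 | 12.4 | 5.5 | 33.8 |
| 5.00 | 18.5 | 9.4 | 29.0 |
| 8.00 | 22.1 | 10.9 | 24.8 |
| 10.0 | 23.3 | 12.1 | 24.0 |
| 12.0 | 25.3 | 13.4 | 23.4 |

gamma run (percent of the left-handed substrate and right-handed substrate together charged)

| time / h | left-handed product / % | right-handed product / % | left-handed substrate / % |
|---|---|---|---|
| 2.50 | 16.3 | 8.9 | 32.0 |
| 5.00 | 25.2 | 15.1 | 23.5 |
| 8.00 | 29.9 | 17.6 | 16.7 |
| 10.0 | 33.2 | 18.8 | 15.7 |
| 12.0 | 34.4 | 20.9 | 14.1 |

Epsilon has twice the catalyst and half the partner of eta, and it reads 17.9% product at 2.50 h, while eta reads 15.8% at 2.00 h and 23.6% at 3.00 h, so catalyst and partner appear to count alike. For the flask at 10 h I therefore reckon 64.4% product.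

Conversion also counts substrate sitting on catalyst, which I treat as a small correction. At 10.0 h, left-handed product plus left-handed substrate falls short of the left-handed charge by 1.90% on the mean of epsilon and gamma. Right-handed substrate is not read, so I assume the same shortfall for it, and I commit to 68.2% converted.

The forecast reasons that the flask “should therefore behave like eta at twice the time” and gives excesses of 26% (19% to 33%) and 23% (19% to 27%), and 66% (61% to 71%) converted, which is less than mine.

The flask gives excesses of 16.5% and 20.4%, and 71.3% converted.

    partner + catalyst intermediate B → free catalyst + right-handed product (k = 1.20 L mol⁻¹ h⁻¹)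
    partner ⇌ dormant form (K = 0.300, k = 0.0560 h⁻¹)
    partner + catalyst intermediate A → free catalyst + left-handed product (k = 2.80 L mol⁻¹ h⁻¹)
    partner → decomposed reagent (k = 0.0200 h⁻¹)
    free catalyst + right-handed substrate ⇌ catalyst intermediate B (K = 2.80 L mol⁻¹, k = 100 L mol⁻¹ h⁻¹)
    free catalyst + left-handed substrate ⇌ catalyst intermediate A (K = 3.10 L mol⁻¹, k = 25.0 L mol⁻¹ h⁻¹)

The flask holds 66.5% product at 10.0 h, against 64.4% from the turnover constant. Catalyst intermediates A and B hold 54.4% of the catalyst there, which is 4.77% of the substrates charged, against my correction of 3.80%. The neighbour flask with 0.52 M of free catalyst, its other charges and time as here, reckons to 87.8% product at 10 h. It holds 87.3% product and has converted 94.2%.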